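**Retrosynthetic overview**

1. The target is a (2S)-5,7,3',4'-tetrahydroxyflavanone whose ring B carbon C5' is bonded to C6'' of apigenin. The strategy rests on C2 of ring C: this benzylic ether carbon (O1–C2) lies β to the C4 carbonyl and loses its configuration by retro-oxa-Michael cleavage of O1–C2 once C4=O exists. C4=O is therefore installed last, and all seven phenols are carried as benzyl ethers, removed by neutral hydrogenolysis.
2. C4=O ⇐ Markovnikov hydration and oxidation of the C3=C4 bond of a (2S)-2-aryl-2H-chromene ⇐ ring-closing metathesis of an (S)-1-arylallyl 2-vinylaryl ether (closes ring C, forms C3=C4).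
3. O1–C2 and the C2 configuration ⇐ iridium-catalysed asymmetric allylic etherification of a 2-vinylphenoxide (ring A) with the (E)-cinnamyl carbonate of the biaryl.
4. C5'–C6'' biaryl bond ⇐ Suzuki coupling of 6-iodo-tri-O-benzylapigenin with the boronate of 3,4-bis(benzyloxy)-5-bromobenzaldehyde (ring B).
5. Ring order: the three flavone rings are bought as apigenin, rings B and A enter as arenes, and ring C is the only ring formed (step 13).

Key step: step 13

**Remarks on the chemistry**

- Benzyl ethers replace methyl ethers throughout. Cleaving seven methyl ethers with a boron trihalide after the C4 carbonyl is in place would expose C2 to Lewis-acid ring opening, whereas hydrogenolysis is neutral.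
- Locants: flavanone unit unprimed (rings A and C) and primed (ring B); flavone unit double-primed.
- Ar* = 3,4-bis(benzyloxy)-5-{5,7-bis(benzyloxy)-2-[4-(benzyloxy)phenyl]-4-oxo-4H-chromen-6-yl}phenyl.
- The tri-ortho-oxygenated biaryl axis is assumed not to be configurationally stable at room temperature, so no atropisomer is controlled.
- The (Sa,Sc,Sc) ligand in step 12 is chosen on the sense of induction expected for aryl-substituted allyl carbonates with heteroatom nucleophiles. The antipode is equally available should the first batch show the opposite sense.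

**Route**

Step 1
Reactants: 1 apigenin
Product: 2 7-(benzyloxy)-2-[4-(benzyloxy)phenyl]-5-hydroxy-4H-chromen-4-one
Conditions: BnBr (2.2 equiv), K2CO3, DMF, rt
Reagents that add atoms: benzyl bromide, BrCc1ccccc1
Why: Williamson etherification should take the free and more acidic 7- and 4'-hydroxyls, while the 5-hydroxyl stays unalkylated at room temperature because it is held in a hydrogen bond to the C4'' carbonyl.

Step 2
Reactants: 2 7-(benzyloxy)-2-[4-(benzyloxy)phenyl]-5-hydroxy-4H-chromen-4-one
Product: 3 7-(benzyloxy)-2-[4-(benzyloxy)phenyl]-5-hydroxy-6-iodo-4H-chromen-4-one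
Conditions: BnMe3N+ ICl2− (1.05 equiv), CaCO3, CH2Cl2/MeOH, rt, dark
Reagents that add atoms: benzyltrimethylammonium dichloroiodate, C[N+](C)(C)Cc1ccccc1.Cl[I-]Cl
Why: Electrophilic aromatic iodination with this reagent is known to go to C6'' (ortho to the free chelated 5''-hydroxyl) in 5-hydroxy-7-alkoxyflavones and not to C8'', with CaCO3 taking up the HCl; the site is to be confirmed by HMBC before the material is carried on.

Step 3
Reactants: 3 7-(benzyloxy)-2-[4-(benzyloxy)phenyl]-5-hydroxy-6-iodo-4H-chromen-4-one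
Product: 4 5,7-bis(benzyloxy)-2-[4-(benzyloxy)phenyl]-6-iodo-4H-chromen-4-one
Conditions: BnBr, K2CO3, Bu4NI (cat.), DMF, 70 °C
Reagents that add atoms: benzyl bromide, BrCc1ccccc1
Why: Williamson etherification of the chelated and flanked 5''-hydroxyl needs heat but has no competing nucleophile left in the molecule.

Step 4
Reactants: 5 3-bromo-4,5-dihydroxybenzaldehyde
Product: 6 3,4-bis(benzyloxy)-5-bromobenzaldehyde
Conditions: BnBr (2.3 equiv), K2CO3, DMF, 50 °C
Reagents that add atoms: benzyl bromide, BrCc1ccccc1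
Why: Double Williamson etherification of the catechol hydroxyls is straightforward and leaves the aldehyde and the bromide untouched.

Step 5
Reactants: 6 3,4-bis(benzyloxy)-5-bromobenzaldehyde
Product: 7 3,4-bis(benzyloxy)-5-(4,4,5,5-tetramethyl-1,3,2-dioxaborolan-2-yl)benzaldehyde
Conditions: B2pin2, Pd(dppf)Cl2 (3 mol %), KOAc, 1,4-dioxane, 90 °C
Reagents that add atoms: bis(pinacolato)diboron, CC1(C)OB(OC1(C)C)B1OC(C)(C)C(C)(C)O1
Why: Miyaura borylation (oxidative addition of the aryl bromide to zerovalent palladium, acetate-assisted transmetalation with the diboron) tolerates the aldehyde and the benzyl ethers.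

Step 6
Reactants: 4 5,7-bis(benzyloxy)-2-[4-(benzyloxy)phenyl]-6-iodo-4H-chromen-4-one; 7 3,4-bis(benzyloxy)-5-(4,4,5,5-tetramethyl-1,3,2-dioxaborolan-2-yl)benzaldehyde
Product: 8 Ar*-carbaldehyde (3,4-bis(benzyloxy)-5-{5,7-bis(benzyloxy)-2-[4-(benzyloxy)phenyl]-4-oxo-4H-chromen-6-yl}benzaldehyde)
Conditions: Pd(OAc)2 (5 mol %), SPhos (10 mol %), K3PO4, toluene/H2O, 90 °C
Reagents that add atoms: none
Why: Suzuki–Miyaura coupling with a bulky electron-rich biarylphosphine is suited to tri-ortho-substituted biaryls; the halide is placed on the flavone because a boronate between two alkoxy groups would protodeboronate.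

Step 7
Reactants: 8 Ar*-carbaldehyde
Product: 9 (E)-3-Ar*-prop-2-enal
Conditions: Ph3P=CHCHO (1.3 equiv), toluene, 80 °C
Reagents that add atoms: (triphenylphosphoranylidene)acetaldehyde, O=CC=P(c1ccccc1)(c1ccccc1)c1ccccc1
Why: Wittig olefination with the stabilised formyl ylide should give the (E)-enal at the aryl aldehyde, the only carbonyl electrophilic enough, since the flavone carbonyl is a vinylogous ester.

Step 8
Reactants: 9 (E)-3-Ar*-prop-2-enal
Product: 10 (E)-3-Ar*-prop-2-en-1-ol
Conditions: NaBH4, CeCl3·7H2O, THF/MeOH, −20 °C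
Reagents that add atoms: none
Why: Luche reduction delivers hydride 1,2 to the enal within minutes at low temperature, conditions under which the flavone carbonyl and its C2''=C3'' bond are not reduced.

Step 9
Reactants: 10 (E)-3-Ar*-prop-2-en-1-ol
Product: 11 (E)-3-Ar*-prop-2-en-1-yl methyl carbonate
Conditions: ClCO2Me, pyridine, CH2Cl2, 0 °C
Reagents that add atoms: methyl chloroformate, COC(=O)Cl
Why: Acylation of the primary allylic alcohol installs the carbonate leaving group that the iridium catalyst ionises in step 12.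

Step 10
Reactants: 12 3,5-bis(benzyloxy)phenol
Product: 13 2-hydroxy-4,6-bis(benzyloxy)benzaldehyde
Conditions: (CH2O)n, MgCl2, Et3N, MeCN, reflux; then aq. HCl
Reagents that add atoms: formaldehyde (as paraformaldehyde), C=O
Why: Magnesium-phenoxide-directed ortho-formylation (Casnati–Skattebøl) delivers formaldehyde within the chelate only ortho to the phenol, and the two ortho positions of 12 are equivalent, so one salicylaldehyde is expected.

Step 11
Reactants: 13 2-hydroxy-4,6-bis(benzyloxy)benzaldehyde
Product: 14 3,5-bis(benzyloxy)-2-vinylphenol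
Conditions: Ph3PCH3Br (2.5 equiv), KOtBu (2.5 equiv), THF, 0 °C to rt; used without storage
Reagents that add atoms: methyltriphenylphosphonium bromide, C[P+](c1ccccc1)(c1ccccc1)c1ccccc1.[Br-]
Why: Wittig methylenation with excess ylide converts the aldehyde to the vinyl group even though the first equivalent of base is spent on the phenol.

Step 12
Reactants: 11 (E)-3-Ar*-prop-2-en-1-yl methyl carbonate; 14 3,5-bis(benzyloxy)-2-vinylphenol
Product: 16 (S)-1-Ar*-prop-2-en-1-yl 3,5-bis(benzyloxy)-2-vinylphenyl ether, via lithium 3,5-bis(benzyloxy)-2-vinylphenoxide 15 (not isolated)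
Conditions: 14, LiN(SiMe3)2, THF, 0 °C; then 11, [Ir(cod)Cl]2 (2 mol %), (Sa,Sc,Sc)-(1,1'-binaphthalene-2,2'-diyl) N,N-bis(1-phenylethyl)phosphoramidite (4 mol %, pre-activated with n-PrNH2), THF, 40–50 °C
Reagents that add atoms: lithium bis(trimethylsilyl)amide, [Li+].C[Si](C)(C)[N-][Si](C)(C)C (supplies only the lithium of 15)
Why: Iridium-catalysed asymmetric allylic etherification: the carbonate ionises to an allyliridium complex of the cyclometalated phosphoramidite catalyst, the aryloxide attacks the aryl-bearing terminus to give the branched ether, and the ligand fixes the face of attack so that C2 is set as S under catalyst control.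

Step 13
Reactants: 16 (S)-1-Ar*-prop-2-en-1-yl 3,5-bis(benzyloxy)-2-vinylphenyl ether
Product: 17 (2S)-5,7-bis(benzyloxy)-2-Ar*-2H-chromene
Conditions: second-generation Grubbs catalyst (H2IMes)(PCy3)Cl2Ru=CHPh (5 mol %), 1,4-benzoquinone (10 mol %), CH2Cl2 (0.01 M), 35 °C, dark
Reagents that add atoms: none
Why: Ring-closing olefin metathesis: the ruthenium benzylidene exchanges onto the terminal allyl alkene of 16, the new alkylidene adds across the ortho vinyl group to a ruthenacyclobutane, and cycloreversion releases chromene 17 and a ruthenium methylidene that re-enters the cycle with loss of ethylene. The closest known reaction is the metathesis of allyl 2-vinylaryl ethers to 2H-chromenes. Ring C is closed as a six-membered ring by forming the C3=C4 double bond between two monosubstituted alkenes that the arene holds ortho to each other. No stereocentre is formed; C2 was set in step 12 and no bond to it is made or broken, so its S configuration should be carried through. The step needs chemoselectivity for the two terminal alkenes over the flavone C2''=C3'' bond, which is trisubstituted, electron-poor and part of the pyranone, and it must avoid double-bond migration and electrocyclic opening of the chromene, hence the benzoquinone as hydride trap, the high dilution, the mild temperature and the exclusion of light.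

Step 14
Reactants: 17 (2S)-5,7-bis(benzyloxy)-2-Ar*-2H-chromene
Product: 19 (2S)-5,7-bis(benzyloxy)-2-Ar*-chroman-4-ol (both C4 epimers), via benzylic 4-hydroperoxide 18 (not isolated)
Conditions: Co(acac)2 (20 mol %), PhSiH3, O2 (1 atm), THF/i-PrOH, rt; then PPh3; crude product used directly
Reagents that add atoms: dioxygen, O=O
Why: Mukaiyama hydration: a cobalt hydride transfers a hydrogen atom to C3 so that the radical sits at C4, benzylic to the trioxygenated ring A, where it is trapped by O2, and PPh3 reduces the hydroperoxide; C2 is not involved and the C4 configuration is irrelevant.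

Step 15
Reactants: 19 (2S)-5,7-bis(benzyloxy)-2-Ar*-chroman-4-ol
Product: 20 (2S)-5,7-bis(benzyloxy)-2-Ar*-chroman-4-one
Conditions: Dess–Martin periodinane, NaHCO3, CH2Cl2, 0 °C to rt
Reagents that add atoms: none
Why: Dess–Martin oxidation of the secondary benzylic alcohol runs under buffered conditions without soluble base, so the C4 carbonyl appears without giving the retro-oxa-Michael pathway a chance to scramble C2.

Step 16
Reactants: 20 (2S)-5,7-bis(benzyloxy)-2-Ar*-chroman-4-one
Product: 21 CNP0176432.1, (2S)-2-{3,4-dihydroxy-5-[5,7-dihydroxy-2-(4-hydroxyphenyl)-4-oxo-4H-chromen-6-yl]phenyl}-5,7-dihydroxychroman-4-one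
Conditions: H2 (1 atm), Pd/C (10 wt %), THF/MeOH, rt; neutral isolation
Reagents that add atoms: none
Why: Catalytic hydrogenolysis cleaves all seven benzyl ethers under neutral conditions that are standard for benzylated flavones and flavanones, so neither acid nor base reaches the now labile C2.

**Compound list**

1 | apigenin | O=c1cc(-c2ccc(O)cc2)oc2cc(O)cc(O)c12 | starting material
2 | 7-(benzyloxy)-2-[4-(benzyloxy)phenyl]-5-hydroxy-4H-chromen-4-one | O=c1cc(-c2ccc(OCc3ccccc3)cc2)oc2cc(OCc3ccccc3)cc(O)c12 | intermediate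
3 | 7-(benzyloxy)-2-[4-(benzyloxy)phenyl]-5-hydroxy-6-iodo-4H-chromen-4-one | O=c1cc(-c2ccc(OCc3ccccc3)cc2)oc2cc(OCc3ccccc3)c(I)c(O)c12 | intermediate
4 | 5,7-bis(benzyloxy)-2-[4-(benzyloxy)phenyl]-6-iodo-4H-chromen-4-one | O=c1cc(-c2ccc(OCc3ccccc3)cc2)oc2cc(OCc3ccccc3)c(I)c(OCc3ccccc3)c12 | intermediate
5 | 3-bromo-4,5-dihydroxybenzaldehyde | O=Cc1cc(O)c(O)c(Br)c1 | starting material
6 | 3,4-bis(benzyloxy)-5-bromobenzaldehyde | O=Cc1cc(OCc2ccccc2)c(OCc2ccccc2)c(Br)c1 | intermediate
7 | 3,4-bis(benzyloxy)-5-(4,4,5,5-tetramethyl-1,3,2-dioxaborolan-2-yl)benzaldehyde | O=Cc1cc(OCc2ccccc2)c(OCc2ccccc2)c(B2OC(C)(C)C(C)(C)O2)c1 | intermediate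
8 | Ar*-carbaldehyde, 3,4-bis(benzyloxy)-5-{5,7-bis(benzyloxy)-2-[4-(benzyloxy)phenyl]-4-oxo-4H-chromen-6-yl}benzaldehyde | O=Cc1cc(OCc2ccccc2)c(OCc2ccccc2)c(-c2c(OCc3ccccc3)cc3oc(-c4ccc(OCc5ccccc5)cc4)cc(=O)c3c2OCc2ccccc2)c1 | intermediate
9 | (E)-3-Ar*-prop-2-enal | O=C/C=C/c1cc(OCc2ccccc2)c(OCc2ccccc2)c(-c2c(OCc3ccccc3)cc3oc(-c4ccc(OCc5ccccc5)cc4)cc(=O)c3c2OCc2ccccc2)c1 | intermediate
10 | (E)-3-Ar*-prop-2-en-1-ol | OC/C=C/c1cc(OCc2ccccc2)c(OCc2ccccc2)c(-c2c(OCc3ccccc3)cc3oc(-c4ccc(OCc5ccccc5)cc4)cc(=O)c3c2OCc2ccccc2)c1 | intermediate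
11 | (E)-3-Ar*-prop-2-en-1-yl methyl carbonate | COC(=O)OC/C=C/c1cc(OCc2ccccc2)c(OCc2ccccc2)c(-c2c(OCc3ccccc3)cc3oc(-c4ccc(OCc5ccccc5)cc4)cc(=O)c3c2OCc2ccccc2)c1 | intermediate
12 | 3,5-bis(benzyloxy)phenol | Oc1cc(OCc2ccccc2)cc(OCc2ccccc2)c1 | starting material
13 | 2-hydroxy-4,6-bis(benzyloxy)benzaldehyde | O=Cc1c(O)cc(OCc2ccccc2)cc1OCc1ccccc1 | intermediate
14 | 3,5-bis(benzyloxy)-2-vinylphenol | C=Cc1c(O)cc(OCc2ccccc2)cc1OCc1ccccc1 | intermediate
15 | lithium 3,5-bis(benzyloxy)-2-vinylphenoxide | [Li+].[O-]c1cc(OCc2ccccc2)cc(OCc2ccccc2)c1C=C | intermediate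
16 | (S)-1-Ar*-prop-2-en-1-yl 3,5-bis(benzyloxy)-2-vinylphenyl ether | C=C[C@@H](c1cc(OCc2ccccc2)c(OCc2ccccc2)c(-c2c(OCc3ccccc3)cc3oc(-c4ccc(OCc5ccccc5)cc4)cc(=O)c3c2OCc2ccccc2)c1)Oc1cc(OCc2ccccc2)cc(OCc2ccccc2)c1C=C | intermediate
17 | (2S)-5,7-bis(benzyloxy)-2-Ar*-2H-chromene | C1=C[C@@H](c2cc(OCc3ccccc3)c(OCc3ccccc3)c(-c3c(OCc4ccccc4)cc4oc(-c5ccc(OCc6ccccc6)cc5)cc(=O)c4c3OCc3ccccc3)c2)Oc2cc(OCc3ccccc3)cc(OCc3ccccc3)c21 | intermediate
18 | (2S)-5,7-bis(benzyloxy)-2-Ar*-chroman-4-yl hydroperoxide, both C4 epimers | OOC1C[C@@H](c2cc(OCc3ccccc3)c(OCc3ccccc3)c(-c3c(OCc4ccccc4)cc4oc(-c5ccc(OCc6ccccc6)cc5)cc(=O)c4c3OCc3ccccc3)c2)Oc2cc(OCc3ccccc3)cc(OCc3ccccc3)c21 | intermediate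
19 | (2S)-5,7-bis(benzyloxy)-2-Ar*-chroman-4-ol, both C4 epimers | OC1C[C@@H](c2cc(OCc3ccccc3)c(OCc3ccccc3)c(-c3c(OCc4ccccc4)cc4oc(-c5ccc(OCc6ccccc6)cc5)cc(=O)c4c3OCc3ccccc3)c2)Oc2cc(OCc3ccccc3)cc(OCc3ccccc3)c21 | intermediate
20 | (2S)-5,7-bis(benzyloxy)-2-Ar*-chroman-4-one | O=C1C[C@@H](c2cc(OCc3ccccc3)c(OCc3ccccc3)c(-c3c(OCc4ccccc4)cc4oc(-c5ccc(OCc6ccccc6)cc5)cc(=O)c4c3OCc3ccccc3)c2)Oc2cc(OCc3ccccc3)cc(OCc3ccccc3)c21 | intermediate
21 | CNP0176432.1, (2S)-2-{3,4-dihydroxy-5-[5,7-dihydroxy-2-(4-hydroxyphenyl)-4-oxo-4H-chromen-6-yl]phenyl}-5,7-dihydroxychroman-4-one | O=C1C[C@@H](c2cc(O)c(O)c(-c3c(O)cc4oc(-c5ccc(O)cc5)cc(=O)c4c3O)c2)Oc2cc(O)cc(O)c21 | target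

**Step count and risk**

Total step count: 16. Longest linear sequence: 12 steps (1 → 2 → 3 → 4 → 8 → 9 → 10 → 11 → 16 → 17 → 19 → 20 → 21; steps 1–3, 6–9 and 12–16).

The three steps most likely to fail:

**Step 12 (allylic etherification).** The phloroglucinol-type aryloxide is ambident and ortho-substituted. C-allylation at the free ring positions, attack at the unsubstituted allyl terminus to give the linear ether, or reduced enantioselectivity may compete with branched O-allylation.

The fallback sets out from carbonate 11 and comes back at ether 16. It moves the stereo-determining step to a small oxygen nucleophile and forms the aryl ether bond by SN2 displacement instead: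
- [Ir(cod)Cl]2 with the (Ra,Rc,Rc) antipode of the phosphoramidite and KOSiEt3 in CH2Cl2 at room temperature should give the branched (R)-1-Ar*-prop-2-en-1-yl triethylsilyl ether F1.
- Bu4NF in THF would free (R)-1-Ar*-prop-2-en-1-ol F2.
- A Mitsunobu reaction of F2 with phenol 14 (PPh3, DIAD, toluene, 0 °C) would form the O1–C2 bond with inversion and deliver 16.

**Step 14 (hydration).** Hydrogen-atom transfer may also reach the flavone C2''=C3'' bond, or the chromene double bond may simply be reduced when oxygen trapping is slow.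

The fallback sets out from chromene 17 and comes back at alcohol 19. It replaces the radical pathway by ionic Markovnikov hydration:
- Oxymercuration with Hg(OAc)2 (1.0 equiv) in THF/H2O at 0 °C places mercury on C3 and water on the benzylic C4, giving the 3-(acetoxymercurio) derivative of the flavan-4-ol F3. The single equivalent and the low temperature are meant to limit mercuration of ring A.
- Reductive demercuration with NaBH4/NaOH in the same flask would give 19, which goes on to step 15.

**Step 13 (metathesis).** Ruthenium may be held back as a chelated 2-alkoxybenzylidene formed at the hindered 2,6-dioxygenated styrene. A ruthenium hydride may also move the allyl double bond into conjugation, which would erase C2 and divert the material.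

The fallback sets out from aldehyde 8 and comes back at flavanone 20. It closes ring C through the O1–C2 bond instead of C3=C4:
- Claisen–Schmidt condensation of 8 with commercial 1-[2-hydroxy-4,6-bis(benzyloxy)phenyl]ethanone (KOH, EtOH/THF, rt) would give the (E)-2'-hydroxychalcone F4.
- An intramolecular oxa-Michael addition catalysed by a cinchona-alkaloid-derived bifunctional thiourea (toluene, rt) would give 20. The pseudoenantiomer that gives the (2S) series is to be picked by screening.
- Only moderate enantioselectivity is expected for an unactivated chalcone, so 20 would be enriched by preparative chromatography on a chiral stationary phase before step 16.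
- This reserve route gives up the carbonyl-last principle, and 20 made this way must be kept free of base.

**Further compounds**

F1 | step 12 | (R)-1-Ar*-prop-2-en-1-yl triethylsilyl ether | C=C[C@H](c1cc(OCc2ccccc2)c(OCc2ccccc2)c(-c2c(OCc3ccccc3)cc3oc(-c4ccc(OCc5ccccc5)cc4)cc(=O)c3c2OCc2ccccc2)c1)O[Si](CC)(CC)CC
F2 | step 12 | (R)-1-Ar*-prop-2-en-1-ol | C=C[C@H](c1cc(OCc2ccccc2)c(OCc2ccccc2)c(-c2c(OCc3ccccc3)cc3oc(-c4ccc(OCc5ccccc5)cc4)cc(=O)c3c2OCc2ccccc2)c1)O
F3 | step 14 | 3-(acetoxymercurio) derivative of flavan-4-ol 19, C2 configuration as in 19, C3 and C4 epimers | OC1C([Hg]OC(C)=O)[C@@H](c2cc(OCc3ccccc3)c(OCc3ccccc3)c(-c3c(OCc4ccccc4)cc4oc(-c5ccc(OCc6ccccc6)cc5)cc(=O)c4c3OCc3ccccc3)c2)Oc2cc(OCc3ccccc3)cc(OCc3ccccc3)c21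
F4 | step 13 | (E)-1-[2-hydroxy-4,6-bis(benzyloxy)phenyl]-3-Ar*-prop-2-en-1-one | O=C(/C=C/c1cc(OCc2ccccc2)c(OCc2ccccc2)c(-c2c(OCc3ccccc3)cc3oc(-c4ccc(OCc5ccccc5)cc4)cc(=O)c3c2OCc2ccccc2)c1)c1c(O)cc(OCc2ccccc2)cc1OCc1ccccc1
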